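The ester is cut between the carbonyl carbon and C1 of the 4-hydroxy-3-methoxyphenyl ring, so the arene enters as a carbanion and the hindered neopentylic alcohol (C1 of the cycloundecadiene ring, next to quaternary C2) never has to attack an electron-rich acyl donor. The alcohol is activated as its imidazole-1-carboxylate. An unprotected, doubly magnesiated 4-iodoguaiacol then forms the aryl–carbonyl bond and gives the natural product in one operation; the phenoxide oxygen at C4 of the arene raises the nucleophilicity of C1 and shields the new ester from over-addition. The 11-membered triene comes from (E)-geranylacetone by enantioselective reverse prenylation and a macrocyclic Heck closure.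

Key step: step 7

Assumption: the (R)-SEGPHOS iridium catalyst is taken to deliver the prenyl unit to the Si face of aldehyde 6 (R carbinol); should the sense of induction prove opposite, (S)-SEGPHOS is used with no other change.

Step 1
Reactants: 1 (E)-geranylacetone
Product: 2 (5E)-6,10-dimethylundeca-1,5,9-trien-2-yl trifluoromethanesulfonate
Conditions: LDA, THF, −78 °C; PhNTf2, −78 → 0 °C
Reagents that add atoms: N-phenylbis(trifluoromethanesulfonimide), O=S(=O)(N(c1ccccc1)S(=O)(=O)C(F)(F)F)C(F)(F)F
Why: Kinetic deprotonation of the methyl ketone at the unhindered CH3 and O-triflation of the terminal lithium enolate (regioselective enol triflate synthesis) should install the alkenyl electrophile for the later ring closure, the two trisubstituted alkenes being spectators.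

Step 2
Reactants: 2 (5E)-6,10-dimethylundeca-1,5,9-trien-2-yl trifluoromethanesulfonate
Product: 4 (5E)-8-(3,3-dimethyloxiran-2-yl)-6-methylocta-1,5-dien-2-yl trifluoromethanesulfonate (racemic), via bromohydrin 3 (not isolated)
Conditions: NBS, THF/H2O, 0 °C; then K2CO3, MeOH, 0 °C → rt
Reagents that add atoms: water, O; N-bromosuccinimide, O=C1CCC(=O)N1Br (bromine carried only in intermediate 3)
Why: The van Tamelen bromohydrin reaction in aqueous THF should select the exposed terminal trisubstituted alkene over the internal one and the electron-poor enol triflate, and carbonate closes the bromohydrin to the epoxide by intramolecular Williamson displacement (its stereocentre is destroyed in step 3).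

Step 3
Reactants: 4 (5E)-8-(3,3-dimethyloxiran-2-yl)-6-methylocta-1,5-dien-2-yl trifluoromethanesulfonate
Product: 6 (5E)-6-methyl-9-oxonona-1,5-dien-2-yl trifluoromethanesulfonate, via diol 5 (not isolated)
Conditions: H5IO6, THF/H2O, 0 °C
Reagents that add atoms: water, O (its oxygen enters intermediate 5 and leaves with acetone)
Why: Periodic acid should hydrolyse the epoxide to the vicinal diol and cleave it (Malaprade glycol cleavage) to the aldehyde and acetone, conditions under which the alkenyl triflate and the remaining trisubstituted alkene are inert.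

Step 4
Reactants: 6 (5E)-6-methyl-9-oxonona-1,5-dien-2-yl trifluoromethanesulfonate; 7 3-methylbuta-1,2-diene
Product: 8 (5E,9R)-9-hydroxy-6,10,10-trimethyldodeca-1,5,11-trien-2-yl trifluoromethanesulfonate
Conditions: π-allyl Ir(III) C,O-benzoate catalyst from [Ir(cod)Cl]2, (R)-SEGPHOS, 4-cyano-3-nitrobenzoic acid and allyl acetate (5 mol%), i-PrOH (2 equiv), toluene, 50 °C
Reagents that add atoms: none
Why: Krische transfer-hydrogenative reverse prenylation: Ir–H from 2-propanol hydrometalates the allene to a dimethylallyl iridium species that adds through its substituted terminus in a closed chair transition state, the ligand directing attack to the Si face to set the R carbinol centre beside the new quaternary carbon, while the alkenyl triflate should not be engaged by the saturated Ir(III) catalyst.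

Step 5
Reactants: 8 (5E,9R)-9-hydroxy-6,10,10-trimethyldodeca-1,5,11-trien-2-yl trifluoromethanesulfonate
Product: 9 (1R,3E,8E)-2,2,9-trimethyl-5-methylidenecycloundeca-3,8-dien-1-ol
Conditions: Pd(OAc)2 (10 mol%), PPh3, n-Bu4NCl, K2CO3, DMF, 70 °C, slow addition (≤2 mM)
Reagents that add atoms: none
Why: Intramolecular Heck reaction: oxidative addition into the alkenyl triflate, 11-endo insertion at the unsubstituted terminus of the neopentylic vinyl group and β-hydride elimination, possible only from the newly bonded CH2 because the next carbon is quaternary, should give the exo-methylene (E)-diene, with the gem-dimethyl group and the (E)-trisubstituted alkene pre-organising the chain and the carbinol centre untouched.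

Step 6
Reactants: 9 (1R,3E,8E)-2,2,9-trimethyl-5-methylidenecycloundeca-3,8-dien-1-ol
Product: 10 (1R,3E,8E)-2,2,9-trimethyl-5-methylidenecycloundeca-3,8-dien-1-yl 1H-imidazole-1-carboxylate
Conditions: CDI (2 equiv), DBU (10 mol%), THF, 40 °C
Reagents that add atoms: 1,1'-carbonyldiimidazole, O=C(n1ccnc1)n1ccnc1
Why: Base-catalysed acyl transfer from CDI to the hindered secondary hydroxyl (imidazole carbamate formation) places the future ester carbonyl on oxygen as an isolable, non-acidic activated carbonate equivalent without touching the stereocentre or the acid-sensitive triene.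

Step 7
Reactants: 10 (1R,3E,8E)-2,2,9-trimethyl-5-methylidenecycloundeca-3,8-dien-1-yl 1H-imidazole-1-carboxylate; 11 4-iodo-2-methoxyphenol
Product: 13 (1R,3E,8E)-2,2,9-trimethyl-5-methylidenecycloundeca-3,8-dien-1-yl 4-hydroxy-3-methoxybenzoate, via magnesiated phenoxide 12 (not isolated)
Conditions: 11 (2 equiv), MeMgCl (2 equiv), LiCl, THF, −30 °C; i-PrMgCl (1.9 equiv), −30 °C → rt; then 10, −40 → 0 °C; aq NH4Cl
Reagents that add atoms: none
Why: MeMgCl deprotonates the phenol and iodine–magnesium exchange at C4 of 11 gives the aryl Grignard 12, whose carbanion adds to the carbamate carbonyl of 10; the tetrahedral intermediate collapses by loss of imidazolide, a better leaving group than the secondary alkoxide, to give the aryl ester, and work-up releases the free phenol. The closest known reaction type is ester synthesis from Grignard reagents and alkyl imidazole-1-carboxylates, combined with halogen–magnesium exchange on unprotected iodophenols in the presence of LiCl. No ring is closed and no stereocentre is formed; C1 of the macrocycle lies two atoms from the reacting carbon and keeps its R configuration. The step needs C- over O-acylation and mono-addition: the C–Mg bond is far more nucleophilic than the magnesium phenoxide at low temperature, and i-PrMgCl is kept sub-stoichiometric so no alkyl Grignard competes. After coupling, the para O–Mg group makes the ester a vinylogous carbonate anion carrying a neopentylic alkoxy group, which should resist a second addition. The conditions are free of acid and radicals, so the triene is preserved.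

Compound list
1 | (E)-geranylacetone, (5E)-6,10-dimethylundeca-5,9-dien-2-one | CC(=O)CC/C=C(C)/CCC=C(C)C | starting material
2 | (5E)-6,10-dimethylundeca-1,5,9-trien-2-yl trifluoromethanesulfonate | C=C(OS(=O)(=O)C(F)(F)F)CC/C=C(C)/CCC=C(C)C | intermediate
3 | (5E)-9-bromo-10-hydroxy-6,10-dimethylundeca-1,5-dien-2-yl trifluoromethanesulfonate (racemic bromohydrin, not isolated) | C=C(OS(=O)(=O)C(F)(F)F)CC/C=C(C)/CCC(Br)C(C)(C)O | intermediate
4 | (5E)-8-(3,3-dimethyloxiran-2-yl)-6-methylocta-1,5-dien-2-yl trifluoromethanesulfonate (racemic) | C=C(OS(=O)(=O)C(F)(F)F)CC/C=C(C)/CCC1OC1(C)C | intermediate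
5 | (5E)-9,10-dihydroxy-6,10-dimethylundeca-1,5-dien-2-yl trifluoromethanesulfonate (racemic diol, not isolated) | C=C(OS(=O)(=O)C(F)(F)F)CC/C=C(C)/CCC(O)C(C)(C)O | intermediate
6 | (5E)-6-methyl-9-oxonona-1,5-dien-2-yl trifluoromethanesulfonate | C=C(OS(=O)(=O)C(F)(F)F)CC/C=C(C)/CCC=O | intermediate
7 | 3-methylbuta-1,2-diene (1,1-dimethylallene) | CC(C)=C=C | starting material
8 | (5E,9R)-9-hydroxy-6,10,10-trimethyldodeca-1,5,11-trien-2-yl trifluoromethanesulfonate | C=CC(C)(C)[C@H](O)CC/C(C)=C/CCC(=C)OS(=O)(=O)C(F)(F)F | intermediate
9 | (1R,3E,8E)-2,2,9-trimethyl-5-methylidenecycloundeca-3,8-dien-1-ol | C=C1/C=C/C(C)(C)[C@H](O)CC/C(C)=C/CC1 | intermediate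
10 | (1R,3E,8E)-2,2,9-trimethyl-5-methylidenecycloundeca-3,8-dien-1-yl 1H-imidazole-1-carboxylate | C=C1/C=C/C(C)(C)[C@H](OC(=O)n2ccnc2)CC/C(C)=C/CC1 | intermediate
11 | 4-iodo-2-methoxyphenol | COc1cc(I)ccc1O | starting material
12 | chloromagnesium 4-(chloromagnesio)-2-methoxyphenolate (not isolated) | COc1cc([Mg]Cl)ccc1O[Mg]Cl | intermediate
13 | (1R,3E,8E)-2,2,9-trimethyl-5-methylidenecycloundeca-3,8-dien-1-yl 4-hydroxy-3-methoxybenzoate | C=C1/C=C/C(C)(C)[C@H](OC(=O)c2ccc(O)c(OC)c2)CC/C(C)=C/CC1 | target

Total step count: 7. Longest linear sequence: 7 steps (1 → 13).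

Steps most likely to fail

Step 7. The iodine–magnesium exchange on the electron-rich phenoxide may stay incomplete, the phenoxide oxygen may be acylated by 10 to a mixed carbonate, or a second aryl addition may occur. The fallback sets out from alcohol 9 and returns at 13. Alcohol 9 is esterified under Yamaguchi conditions (2,4,6-trichlorobenzoyl chloride, Et3N, then DMAP, toluene) with commercial 4-acetoxy-3-methoxybenzoic acid to give (1R,3E,8E)-2,2,9-trimethyl-5-methylidenecycloundeca-3,8-dien-1-yl 4-acetoxy-3-methoxybenzoate F1. The aryl acetate is then removed selectively by aminolysis with pyrrolidine in CH2Cl2 at 0 °C, which should leave the hindered benzoate intact and give 13.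

Step 5. Oligomerisation may outrun closure of the 11-membered ring, insertion may occur in the exo mode, or Pd–H may re-add and isomerise the diene. The fallback sets out from 8 and returns at 9. The hydroxyl is silylated (TBSOTf, 2,6-lutidine) to (5E,9R)-9-[(tert-butyldimethylsilyl)oxy]-6,10,10-trimethyldodeca-1,5,11-trien-2-yl trifluoromethanesulfonate F2. Hydroboration of the monosubstituted alkene with 9-BBN and oxidation with NaBO3 gives the primary alcohol (5E,9R)-9-[(tert-butyldimethylsilyl)oxy]-12-hydroxy-6,10,10-trimethyldodeca-1,5-dien-2-yl trifluoromethanesulfonate F3, and Dess–Martin oxidation gives the aldehyde (5E,9R)-9-[(tert-butyldimethylsilyl)oxy]-6,10,10-trimethyl-12-oxododeca-1,5-dien-2-yl trifluoromethanesulfonate F4. An intramolecular Nozaki–Hiyama–Kishi coupling (CrCl2, cat. NiCl2, DMSO/THF, high dilution) of the alkenyl triflate with the aldehyde closes the ring to the allylic alcohol (5E,9R)-9-[(tert-butyldimethylsilyl)oxy]-6,10,10-trimethyl-2-methylidenecycloundec-5-en-1-ol F5; both carbinol epimers are usable. Dehydration with the Burgess reagent, which can only eliminate toward the ring CH2, gives tert-butyldimethyl{[(1R,3E,8E)-2,2,9-trimethyl-5-methylidenecycloundeca-3,8-dien-1-yl]oxy}silane F6, and TBAF in THF gives 9.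

Step 4. Facial selectivity may be insufficient on this aliphatic aldehyde, or the alkenyl triflate may erode under the iridium/alcohol conditions. The fallback sets out from 6 and returns at 8. Indium-mediated Barbier reverse prenylation with prenyl bromide in aqueous THF (γ-selective) gives racemic (5E)-9-hydroxy-6,10,10-trimethyldodeca-1,5,11-trien-2-yl trifluoromethanesulfonate F7. Dess–Martin oxidation gives the ketone (5E)-6,10,10-trimethyl-9-oxododeca-1,5,11-trien-2-yl trifluoromethanesulfonate F8. Corey–Bakshi–Shibata reduction with the (S)-methyl oxazaborolidine and catecholborane in toluene at low temperature, the tertiary alkyl group acting as the large substituent, should give the R alcohol 8 without hydroboration of the alkenes.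

Further compounds
F1 | step 7 | (1R,3E,8E)-2,2,9-trimethyl-5-methylidenecycloundeca-3,8-dien-1-yl 4-acetoxy-3-methoxybenzoate | C=C1/C=C/C(C)(C)[C@H](OC(=O)c2ccc(OC(C)=O)c(OC)c2)CC/C(C)=C/CC1
F2 | step 5 | (5E,9R)-9-[(tert-butyldimethylsilyl)oxy]-6,10,10-trimethyldodeca-1,5,11-trien-2-yl trifluoromethanesulfonate | C=CC(C)(C)[C@H](O[Si](C)(C)C(C)(C)C)CC/C(C)=C/CCC(=C)OS(=O)(=O)C(F)(F)F
F3 | step 5 | (5E,9R)-9-[(tert-butyldimethylsilyl)oxy]-12-hydroxy-6,10,10-trimethyldodeca-1,5-dien-2-yl trifluoromethanesulfonate | OCCC(C)(C)[C@H](O[Si](C)(C)C(C)(C)C)CC/C(C)=C/CCC(=C)OS(=O)(=O)C(F)(F)F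
F4 | step 5 | (5E,9R)-9-[(tert-butyldimethylsilyl)oxy]-6,10,10-trimethyl-12-oxododeca-1,5-dien-2-yl trifluoromethanesulfonate | O=CCC(C)(C)[C@H](O[Si](C)(C)C(C)(C)C)CC/C(C)=C/CCC(=C)OS(=O)(=O)C(F)(F)F
F5 | step 5 | (5E,9R)-9-[(tert-butyldimethylsilyl)oxy]-6,10,10-trimethyl-2-methylidenecycloundec-5-en-1-ol (epimers at C1) | C=C1C(O)CC(C)(C)[C@H](O[Si](C)(C)C(C)(C)C)CC/C(C)=C/CC1
F6 | step 5 | tert-butyldimethyl{[(1R,3E,8E)-2,2,9-trimethyl-5-methylidenecycloundeca-3,8-dien-1-yl]oxy}silane | C=C1/C=C/C(C)(C)[C@H](O[Si](C)(C)C(C)(C)C)CC/C(C)=C/CC1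
F7 | step 4 | (5E)-9-hydroxy-6,10,10-trimethyldodeca-1,5,11-trien-2-yl trifluoromethanesulfonate (racemic) | C=CC(C)(C)C(O)CC/C(C)=C/CCC(=C)OS(=O)(=O)C(F)(F)F
F8 | step 4 | (5E)-6,10,10-trimethyl-9-oxododeca-1,5,11-trien-2-yl trifluoromethanesulfonate | C=CC(C)(C)C(=O)CC/C(C)=C/CCC(=C)OS(=O)(=O)C(F)(F)F
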